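The runs stem from a simulated flask from invented constants, and the scatter is random.

You want to know how much target this flask holds at 2.5 h, and which move at that moment adds the most.

| flask | electrophile | free base | solid nucleophile | temperature | remark | time |
|---|---|---|---|---|---|---|
| gamma | 0.30 M | 1 equiv | 0.90 equiv | 100 °C | the very flask that is asked about, followed so far |  |
| eta | 0.30 M | 1 equiv | 0.90 equiv | 106 °C | run made earlier |  |
| flask | 0.30 M | 1.00 equiv | 0.900 equiv | 100 °C |  | 2.5 h |

- gamma (time / min: target / %): 12.0: 45.6; 20.0: 48.7; 30.0: 47.4; 40.0: 52.6; 60.0: 55.4; 90.0: 60.3; 150: 63.8
- eta (time / min: target / %): 12.0: 44.9; 20.0: 50.0; 30.0: 52.3; 40.0: 54.0; 60.0: 59.7; 90.0: 64.4; 150: 69.5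

(each reading ± 1 percentage point)

- grey: at 2.5 h take out 90 % of the target then present, then wait 80 min
- blue: at 2.5 h add free base, 100 % of the amount charged, then wait 80 min
- red: at 2.5 h raise the temperature by 25 K, then wait 80 min
- amber: change nothing and wait 80 min more
- teal: at 2.5 h add free base, 50.0 % of the amount charged, then wait 80 min

1. target, in percent of the electrophile first charged, at 2.5 h
2. the option that brings most further target ("none" if no option brings more than 2 percentage points) (grey / blue / red / amber / teal / none)
3. target present, with what was taken out counted in, in percent of the electrophile first charged, after red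
4. target present, with what was taken out counted in, in percent of the electrophile first charged, after teal

- percentages count the electrophile that a species holds: one homo dimer counts as two
- solid, in amounts per volume of the solution: solid nucleophile
- target taken out counts as made
- steps thought possible: electrophile + nucleophile -> acid set free + target; nucleophile + acid set free <-> protonated nucleophile; acid set free + free base <-> salt of the base; 2 electrophile -> homo dimer; solid nucleophile <-> nucleophile
- at the start none of the solid nucleophile is in solution
- additions bring no volume worth counting

First, where does the quick part stop? Each target sets one acid free, and if that acid takes a second nucleophile, target stalls at the burst ceiling Y, half of the nucleophile charge: 45.0 % of the electrophile. The gamma run reads 45.6 % at 12.0 min, a ratio to Y of 1.01, so this reading lies at Y within its scatter.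

Second, what does target past Y cost? Counting acid and nucleophile, and leaving out their small free forms, each further target takes two salt of the base. So T = Y + S/2, with T the target and S the salt, both in percent of the electrophile charged. The gamma reading at 150 min, 63.8 %, lies 19 percentage points above Y, so S is 37.6 %, and by this count 62.4 % of the free base still stands in this flask.

Third, which is the bigger move, heat or base? Work in powers of ten. The eta run reads 59.7 % at 60.0 min and the gamma run 60.3 % at 90.0 min, so going from 100 °C to 106 °C shortens the time by a reading of 0.176 in the logarithm. Red's 25 K is about 4 such steps, or 0.704. Blue, if the pace follows free base, gives 0.415. The heat term is larger than the base term, so my reckoning says red, with about 63.8 % now.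

The forecast says 64 % and red, with 73 % after red and 69.5 % after teal: “Red gains about 9, making it best, if dimerisation stays minor.”

The flask gives 64.4 % and red, which adds 12 points against 7.3 points for blue, with 76.8 % after red and 70.4 % after teal.

    electrophile + nucleophile → acid set free + target (k = 1.60 M⁻¹ min⁻¹, Ea = 89.0 kJ mol⁻¹)
    nucleophile + acid set free ⇌ protonated nucleophile, settled at all times (K = 20000 M⁻¹, ΔH = −31.0 kJ mol⁻¹)
    acid set free + free base ⇌ salt of the base (K = 500 M⁻¹, k = 2.70 M⁻¹ min⁻¹, Ea = 73.0 kJ mol⁻¹, ΔH = −20.0 kJ mol⁻¹)
    2 electrophile → homo dimer (k = 0.00760 M⁻¹ min⁻¹, Ea = 100 kJ mol⁻¹)
    solid nucleophile ⇌ nucleophile, rate k5*(cs5 - [nucleophile]) while solid is left; crystals form when [nucleophile] > cs5 (solubility = 0.240 M, k = 0.160 min⁻¹)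
    (constants at 100 °C)

In this flask at 150 min the salt of the base stands at 0.116 M, which is 38.7 % of the electrophile charged, so Y + S/2 gives 64.3 %. To part from the forecast's "now", a run needs another charge of solid nucleophile: with the other amounts and the time held, the answer has moved by 5 points at 0.805 equiv and at 1.00 equiv. The neighbouring flask is charged with 0.540 equiv of solid nucleophile, so its Y is 27.0 %. Its salt of the base, 0.101 M at 150 min, is 33.7 % of the electrophile charged, so the reckoning gives 43.9 %, and that neighbouring flask holds 44.0 % of target.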